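The depside ester linking the ring A C1 carbonyl to ring B O-4 is the obvious retrosynthetic cut, but the plan rests on the ring A C2–CH2 bond. In ring A the C1 carboxyl carbon is flanked by a methoxy group at C6 and by the 2-oxoheptyl chain at C2. 2,4-Dimethoxybenzoic acid therefore offers only one ortho C–H bond to a carboxylate-bound metal. One operation under trivalent rhodium catalysis couples this acid with a hexanoyl-derived sulfoxonium ylide. It forms the aryl–CH2 bond and closes the enol lactone of 6,8-dimethoxy-3-pentylisocoumarin, a masked keto acid. Hydroxide opening, carbodiimide esterification with an O-2-methylated benzyl olivetolate and hydrogenolysis complete the route.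

Key step: step 2

Remark on the chemistry: the target is achiral, so no stereocentre has to be set. Ring A is numbered C1 (ester carbonyl), C2 (2-oxoheptyl), C4 and C6 (methoxy). Ring B is numbered C1 (CO2H), C2 (methoxy), C4 (depside oxygen), C6 (pentyl).

Remark on the chemistry: ring B needs O-2 methylated and O-4 free, which is the reverse of the innate reactivity of olivetolates. O-4 is therefore masked for one stage as an allyl ether, which is orthogonal to the benzyl ester.

Step 1
Reactants: 1 trimethylsulfoxonium iodide; 2 hexanoyl chloride
Product: 4 dimethylsulfoxonium 2-oxoheptylide, via dimethylsulfoxonium methylide 3 (not isolated)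
Conditions: 1 (3 equiv), KOtBu (3 equiv), THF, reflux; then 2 (1 equiv), 0 °C → rt
Reagents that add atoms: none
Why: Acylation of the Corey–Chaykovsky methylide 3 at carbon by the acid chloride, followed by deprotonation of the acylsulfoxonium salt by a second equivalent of 3, is the standard entry to carbonyl-stabilised sulfoxonium ylides, and the excess of 3 also intercepts any ketene formed by dehydrochlorination to give the same product.

Step 2
Reactants: 5 2,4-dimethoxybenzoic acid; 4 dimethylsulfoxonium 2-oxoheptylide
Product: 7 6,8-dimethoxy-3-pentyl-1H-isochromen-1-one, via keto acid 6 (not isolated)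
Conditions: [RhCl2(C5Me5)]2 (4 mol%), AgSbF6 (16 mol%), NaOAc (50 mol%), 4 (1.5 equiv, in portions), DCE, 80 °C, N2; crude then TsOH·H2O (cat.), toluene, 80 °C to close any residual 6
Reagents that add atoms: none
Why: The cationic trivalent rhodium species, held by the carboxylate of 5, cleaves the C6–H bond (ring A C2 of the target) by acetate-assisted concerted metalation–deprotonation to give a five-membered rhodacycle; the ylide carbon of 4 then binds, dimethyl sulfoxide leaves to give a rhodium carbene, the aryl group migrates onto the carbene carbon, and protonolysis releases keto acid 6 and the catalyst. The closest known reaction type is the carboxylate- or amide-directed C–H acylmethylation and annulation of arenes with alpha-carbonyl sulfoxonium ylides under C5Me5-rhodium or arene-ruthenium catalysis, which converts benzoic acids into 3-substituted isocoumarins. The one new ring, the six-membered enol lactone, closes by 6-exo-trig attack of the carboxyl oxygen on the ketone carbonyl followed by loss of water across C3–C4. No stereocentre is created. The step needs site selectivity and mono-functionalisation: the C2 methoxy group of 5 blocks one ortho position, the electron-rich C3–H and C5–H bonds are out of reach of the bound metal, and lactonisation removes the directing group after a single insertion. Matching AgSbF6 exactly to chloride leaves no free silver ion and portionwise ylide addition keeps its concentration low, which should curb protodecarboxylation of the electron-rich acid and O-alkylation of the carboxylate by protonated ylide.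

Step 3
Reactants: 7 6,8-dimethoxy-3-pentyl-1H-isochromen-1-one
Product: 6 2,4-dimethoxy-6-(2-oxoheptyl)benzoic acid
Conditions: KOH (2 M aq., 3 equiv), 1,4-dioxane, 60 °C; then 1 M HCl to pH 3, 0 °C, EtOAc extraction, cold concentration, used at once
Reagents that add atoms: potassium hydroxide, [K+].[OH-]
Why: Saponification of the enol lactone is driven to completion because the released enolate tautomerises to the ketone and the carboxylate resists re-addition, while cold, brief acidification and immediate use should prevent acid-catalysed re-closure to 7.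

Step 4
Reactants: 8 olivetolic acid (2,4-dihydroxy-6-pentylbenzoic acid)
Product: 9 benzyl 2,4-dihydroxy-6-pentylbenzoate
Conditions: BnBr (1.05 equiv), KHCO3 (1.2 equiv), DMF, rt
Reagents that add atoms: benzyl bromide, BrCc1ccccc1
Why: This is an SN2 alkylation of the carboxylate, since KHCO3 ionises only the carboxylic acid and leaves both phenols protonated, and room temperature avoids the thermal decarboxylation typical of resorcylic acids.

Step 5
Reactants: 9 benzyl 2,4-dihydroxy-6-pentylbenzoate
Product: 11 benzyl 4-(allyloxy)-2-methoxy-6-pentylbenzoate, via 4-O-allyl ether 10 (not isolated)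
Conditions: allyl bromide (1.0 equiv), K2CO3 (3 equiv), acetone, rt; then MeI (5 equiv), 50 °C, closed flask
Reagents that add atoms: allyl bromide, C=CCBr; iodomethane, CI
Why: Two Williamson etherifications run in sequence in one flask, because the 2-OH is locked in a hydrogen bond to the ester carbonyl and is alkylated far more slowly than the 4-OH, so one equivalent of allyl bromide should cap O-4 first and excess iodomethane with warming then methylates O-2.

Step 6
Reactants: 11 benzyl 4-(allyloxy)-2-methoxy-6-pentylbenzoate
Product: 12 benzyl 4-hydroxy-2-methoxy-6-pentylbenzoate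
Conditions: Pd(PPh3)4 (3 mol%), morpholine (5 equiv), THF, rt
Reagents that add atoms: none
Why: In this Tsuji–Trost-type deallylation zerovalent palladium ionises the allyl aryl ether to a pi-allyl complex and a stabilised phenoxide, morpholine captures the allyl unit, and the benzyl ester and methyl ether are left untouched.

Step 7
Reactants: 6 2,4-dimethoxy-6-(2-oxoheptyl)benzoic acid; 12 benzyl 4-hydroxy-2-methoxy-6-pentylbenzoate
Product: 13 benzyl 4-{[2,4-dimethoxy-6-(2-oxoheptyl)benzoyl]oxy}-2-methoxy-6-pentylbenzoate
Conditions: 12 (1.2 equiv), DMAP (10 mol%), DCC (1.2 equiv, added last and slowly), toluene–CH2Cl2, 0 °C → rt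
Reagents that add atoms: none
Why: Steglich esterification is the customary way to join hindered depside halves, the phenol is present in excess before the carbodiimide is added so that the activated acyl species is intercepted intermolecularly, and under these near-neutral conditions the only realistic diversion, re-closure to 7, returns material that can be recycled through step 3.

Step 8
Reactants: 13 benzyl 4-{[2,4-dimethoxy-6-(2-oxoheptyl)benzoyl]oxy}-2-methoxy-6-pentylbenzoate
Product: 14 4-{[2,4-dimethoxy-6-(2-oxoheptyl)benzoyl]oxy}-2-methoxy-6-pentylbenzoic acid (CNP0169128.0)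
Conditions: H2 (1 atm), 10% Pd/C, EtOAc, rt
Reagents that add atoms: none
Why: Catalytic hydrogenolysis of the benzyl ester under neutral conditions frees the ring B carboxylic acid without exposing the acid- and base-sensitive keto depside to hydrolysis, and the non-conjugated ketone, the aryl ester and the methyl ethers are inert to H2 over Pd/C at ambient pressure.

Compound list
1 | trimethylsulfoxonium iodide | C[S+](C)(C)=O.[I-] | starting material
2 | hexanoyl chloride | CCCCCC(=O)Cl | starting material
3 | dimethylsulfoxonium methylide | C=S(C)(C)=O | intermediate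
4 | dimethylsulfoxonium 2-oxoheptylide | CCCCCC(=O)C=S(C)(C)=O | intermediate
5 | 2,4-dimethoxybenzoic acid | COc1ccc(C(=O)O)c(OC)c1 | starting material
6 | 2,4-dimethoxy-6-(2-oxoheptyl)benzoic acid | CCCCCC(=O)Cc1cc(OC)cc(OC)c1C(=O)O | intermediate
7 | 6,8-dimethoxy-3-pentyl-1H-isochromen-1-one | CCCCCC1=Cc2cc(OC)cc(OC)c2C(=O)O1 | intermediate
8 | olivetolic acid | CCCCCc1cc(O)cc(O)c1C(=O)O | starting material
9 | benzyl 2,4-dihydroxy-6-pentylbenzoate | CCCCCc1cc(O)cc(O)c1C(=O)OCc1ccccc1 | intermediate
10 | benzyl 4-(allyloxy)-2-hydroxy-6-pentylbenzoate | CCCCCc1cc(OCC=C)cc(O)c1C(=O)OCc1ccccc1 | intermediate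
11 | benzyl 4-(allyloxy)-2-methoxy-6-pentylbenzoate | CCCCCc1cc(OCC=C)cc(OC)c1C(=O)OCc1ccccc1 | intermediate
12 | benzyl 4-hydroxy-2-methoxy-6-pentylbenzoate | CCCCCc1cc(O)cc(OC)c1C(=O)OCc1ccccc1 | intermediate
13 | benzyl 4-{[2,4-dimethoxy-6-(2-oxoheptyl)benzoyl]oxy}-2-methoxy-6-pentylbenzoate | CCCCCC(=O)Cc1cc(OC)cc(OC)c1C(=O)Oc1cc(CCCCC)c(C(=O)OCc2ccccc2)c(OC)c1 | intermediate
14 | 4-{[2,4-dimethoxy-6-(2-oxoheptyl)benzoyl]oxy}-2-methoxy-6-pentylbenzoic acid | CCCCCC(=O)Cc1cc(OC)cc(OC)c1C(=O)Oc1cc(CCCCC)c(C(=O)O)c(OC)c1 | target

Total step count: 8.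
Longest linear sequence: 5 (steps 1, 2, 3, 7, 8, or steps 4, 5, 6, 7, 8).

Steps most likely to fail

**Step 2.** Metalation of the hindered, electron-rich acid may be slow. Protodecarboxylation, O-alkylation of the carboxylate by protonated ylide or thermal decay of the ylide could then outrun C–C bond formation. The fallback replaces catalytic C–H activation by stoichiometric directed metalation; it sets out from 5 and comes back at 7.
- Acid 5 is converted (SOCl2, then Et2NH) into N,N-diethyl-2,4-dimethoxybenzamide F1.
- Amide-directed ortho-lithiation at C6 (s-BuLi, TMEDA, THF, −78 °C) and a MeI quench give N,N-diethyl-2,4-dimethoxy-6-methylbenzamide F2.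
- Lateral lithiation of the methyl group (LiN(iPr)2, THF, −78 °C) and acylation with N-methoxy-N-methylhexanamide give N,N-diethyl-2,4-dimethoxy-6-(2-oxoheptyl)benzamide F3.
- Heating with TsOH·H2O in toluene cyclises the keto amide with loss of the amine to 7.

**Step 7.** The oxygen of the side-chain ketone or its enol may capture the activated carboxyl intramolecularly (re-lactonisation) faster than the weakly nucleophilic phenol attacks, and acyl migration within the carbodiimide adduct may add to the loss. The fallback removes the internal nucleophile by masking the ketone; it sets out from 6 and comes back at 13.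
- The carboxylate of 6 is alkylated (allyl bromide, KHCO3, DMF) to allyl 2,4-dimethoxy-6-(2-oxoheptyl)benzoate F4.
- Low-temperature ketalisation (Me3SiOCH2CH2OSiMe3, cat. Me3SiOTf, CH2Cl2, −78 → −20 °C) gives allyl 2,4-dimethoxy-6-[(2-pentyl-1,3-dioxolan-2-yl)methyl]benzoate F5.
- Pd(PPh3)4 and morpholine release 2,4-dimethoxy-6-[(2-pentyl-1,3-dioxolan-2-yl)methyl]benzoic acid F6.
- DCC/DMAP coupling with 12 gives benzyl 4-({2,4-dimethoxy-6-[(2-pentyl-1,3-dioxolan-2-yl)methyl]benzoyl}oxy)-2-methoxy-6-pentylbenzoate F7.
- Mild deketalisation (pyridinium tosylate, wet acetone, 40 °C) delivers 13.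

**Step 5.** Site selectivity between the two phenolic oxygens may erode in the first alkylation, and unreacted allyl bromide may carry over into the methylation stage. The fallback fixes the regiochemistry by ring formation instead of relative nucleophilicity; it sets out from 8 and comes back at 10.
- Acid 8 is condensed with acetone ((CF3CO)2O, CF3CO2H, 0 °C → rt), tying O-2 and the carboxyl together as 7-hydroxy-2,2-dimethyl-5-pentyl-4H-1,3-benzodioxin-4-one F8.
- The only free phenol is allylated (allyl bromide, K2CO3, acetone) to 7-(allyloxy)-2,2-dimethyl-5-pentyl-4H-1,3-benzodioxin-4-one F9.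
- Opening with sodium benzyloxide (BnOH, NaH, THF, 0 °C → rt) gives 10.
- Compound 10 is isolated this time and methylated separately (MeI, K2CO3) to 11.

Further compounds
F1 | step 2 | N,N-diethyl-2,4-dimethoxybenzamide | CCN(CC)C(=O)c1ccc(OC)cc1OC
F2 | step 2 | N,N-diethyl-2,4-dimethoxy-6-methylbenzamide | CCN(CC)C(=O)c1c(C)cc(OC)cc1OC
F3 | step 2 | N,N-diethyl-2,4-dimethoxy-6-(2-oxoheptyl)benzamide | CCCCCC(=O)Cc1cc(OC)cc(OC)c1C(=O)N(CC)CC
F4 | step 7 | allyl 2,4-dimethoxy-6-(2-oxoheptyl)benzoate | CCCCCC(=O)Cc1cc(OC)cc(OC)c1C(=O)OCC=C
F5 | step 7 | allyl 2,4-dimethoxy-6-[(2-pentyl-1,3-dioxolan-2-yl)methyl]benzoate | CCCCCC1(Cc2cc(OC)cc(OC)c2C(=O)OCC=C)OCCO1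
F6 | step 7 | 2,4-dimethoxy-6-[(2-pentyl-1,3-dioxolan-2-yl)methyl]benzoic acid | CCCCCC1(Cc2cc(OC)cc(OC)c2C(=O)O)OCCO1
F7 | step 7 | benzyl 4-({2,4-dimethoxy-6-[(2-pentyl-1,3-dioxolan-2-yl)methyl]benzoyl}oxy)-2-methoxy-6-pentylbenzoate | CCCCCC1(Cc2cc(OC)cc(OC)c2C(=O)Oc2cc(CCCCC)c(C(=O)OCc3ccccc3)c(OC)c2)OCCO1
F8 | step 5 | 7-hydroxy-2,2-dimethyl-5-pentyl-4H-1,3-benzodioxin-4-one | CCCCCc1cc(O)cc2c1C(=O)OC(C)(C)O2
F9 | step 5 | 7-(allyloxy)-2,2-dimethyl-5-pentyl-4H-1,3-benzodioxin-4-one | CCCCCc1cc(OCC=C)cc2c1C(=O)OC(C)(C)O2
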